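## Retrosynthetic overview

1. Feature: in ring B (C5–C10) the quaternary C10 carries a methyl and the C1 methylene, which is the α-carbon pattern of methacrolein. C5 and C7 carry their substituents 1,3 to each other like positions 1 and 3 of a butadiene, and H5 and CH3-10 are cis, as a formyl-endo [4+2] addition delivers.
2. Late disconnections: the C4 acetate and C3 angelate come from acylations. C8=O and C7–H go back to a C6=C7 alkene through allylic oxidation, hydrogenation and equilibration of C7.
3. Ring A: the C3–C4 bond comes from SmI2 pinacol closure of a C3 aldehyde onto a C4 methyl ketone, both grown from the CHO (C1) and CH2OSi (C4) handles of the cycloadduct.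
4. Ring B: C5–C10 and C8–C9 come from a catalytic enantioselective Diels–Alder reaction of methacrolein with (E)-CH2=C(iPr)CH=CHCH2OTBS, which is made by enyne cross-metathesis.
5. Order of ring formation: ring B in step 2, then ring A in step 10.

Key step: step 2

Remark on numbering: atoms carry eudesmane numbers (ring A = C1–C5, C10; ring B = C5–C10; C15 = methyl on C4). β is the face carrying CH3-10 and H5, and α is the opposite face.

Assumption: the sense of induction in step 2 is taken from the formyl C–H···O binding model of this catalyst class. On that basis the (R)-prolinol series is chosen.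

## Route

Step 1
Reactants: 1 3-methylbut-1-yne; 2 allyl tert-butyldimethylsilyl ether
Product: 3 (E)-tert-butyl(dimethyl)[(5-methyl-4-methylidenehex-2-en-1-yl)oxy]silane
Conditions: 2 (3 equiv), second-generation Grubbs catalyst RuCl2(=CHPh)(PCy3)(H2IMes) (5 mol%), CH2Cl2, 40 °C, sealed vessel; Z isomer removed by chromatography
Reagents that add atoms: none
Why: Ruthenium-carbene enyne cross-metathesis of a terminal alkyne with a terminal alkene places the alkyne substituent on the internal diene carbon (1,3-disubstituted butadiene); allyl silyl ethers are standard partners, and reversible secondary metathesis should favour the E isomer, the only one that can reach the s-cis form needed next.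

Step 2
Reactants: 3 (E)-diene; 4 methacrolein
Product: 5 (1R,2S)-2-{[tert-butyl(dimethyl)silyl]oxymethyl}-1-methyl-4-(propan-2-yl)cyclohex-3-ene-1-carbaldehyde (CHO and CH2OTBS cis; ring C1 = C10, ring C2 = C5)
Conditions: (3aR)-1-(2-methylphenyl)-3,3-diphenyltetrahydro-1H,3H-pyrrolo[1,2-c][1,3,2]oxazaborole (20 mol%), Tf2NH (18 mol%), 4 (3 equiv), CH2Cl2, −78 → −40 °C
Reagents that add atoms: none
Why: The protonated oxazaborolidine binds the formyl oxygen of s-trans methacrolein (B–O bond plus formyl C–H···O contact), lowers its LUMO and lets the s-cis diene add in a concerted but asynchronous [4+2] cycloaddition in which C8–C9 bonding runs ahead of C5–C10 bonding. The closest known reaction type is the oxazaborolidinium-catalysed enantioselective Diels–Alder reaction of 2-substituted acroleins with acyclic alkyl-substituted butadienes. Ring B closes in this single intermolecular six-centre event, which leaves the C6=C7 double bond. C10 is set by the catalyst, whose convex-face phenyl group lies under the bound enal so that in the (R)-series only the Si face of the α-carbon is open to C5; C5 is set relative to C10 by the E geometry of the diene and the formyl-endo orientation favoured under Lewis acid catalysis, which puts CH2OTBS and CHO cis and hence H5 and CH3-10 cis. Regio-, endo- and enantioselectivity are all needed: the 1-alkyl and 3-isopropyl groups both enlarge the HOMO coefficient at C8, which pairs with the β-carbon C9, so the ortho and para preferences agree; the acyclic diene has no bridging CH2 that would push the α-methyl group endo; and the bulky silyl group keeps the ether oxygen from competing for boron.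

Step 3
Reactants: 5 cycloadduct aldehyde
Product: 6 methyl (E)-3-[(1S,2S)-2-{[tert-butyl(dimethyl)silyl]oxymethyl}-1-methyl-4-(propan-2-yl)cyclohex-3-en-1-yl]prop-2-enoate
Conditions: (MeO)2P(O)CH2CO2Me, NaH, THF, 0 °C → rt
Reagents that add atoms: trimethyl phosphonoacetate, COC(=O)CP(=O)(OC)OC
Why: Horner–Wadsworth–Emmons olefination of a non-enolisable neopentyl aldehyde adds C2 and C3 as the E enoate without touching C5 or C10.

Step 4
Reactants: 6 enoate
Product: 7 methyl 3-[(1S,2S)-2-{[tert-butyl(dimethyl)silyl]oxymethyl}-1-methyl-4-(propan-2-yl)cyclohex-3-en-1-yl]propanoate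
Conditions: Mg turnings, MeOH, 0 °C → rt
Reagents that add atoms: none
Why: Magnesium in methanol reduces conjugated esters by single-electron transfer, so C1=C2 is saturated while the isolated C6=C7 bond and the silyl ether stay intact; the methyl ester makes methoxide exchange invisible.

Step 5
Reactants: 7 silyl ether ester
Product: 8 methyl 3-[(1S,2S)-2-(hydroxymethyl)-1-methyl-4-(propan-2-yl)cyclohex-3-en-1-yl]propanoate
Conditions: Bu4NF, THF, 0 °C → rt
Reagents that add atoms: none
Why: Fluoride-driven desilylation frees the primary C4 alcohol, and seven-membered lactonisation onto the ester is not competitive.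

Step 6
Reactants: 8 hydroxy ester
Product: 9 methyl 3-[(1S,2S)-2-formyl-1-methyl-4-(propan-2-yl)cyclohex-3-en-1-yl]propanoate
Conditions: Dess–Martin periodinane, NaHCO3, CH2Cl2, 0 °C; crude product used at once
Reagents that add atoms: none
Why: Buffered Dess–Martin oxidation is neutral enough to give the β,γ-unsaturated aldehyde without moving C6=C7 into conjugation or epimerising C5.

Step 7
Reactants: 9 aldehyde ester
Product: 10 methyl 3-[(1S,2S)-2-(1-hydroxyethyl)-1-methyl-4-(propan-2-yl)cyclohex-3-en-1-yl]propanoate (both carbinol epimers at C4)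
Conditions: MeMgBr (1.1 equiv), Et2O/THF, −78 °C; aq NH4Cl
Reagents that add atoms: methylmagnesium bromide, C[Mg]Br
Why: Grignard 1,2-addition to the aldehyde at −78 °C is much faster than ester attack or enolisation and brings in C15; the new carbinol centre is left undefined because step 9 oxidises it.

Step 8
Reactants: 10 hydroxy ester
Product: 11 3-[(1S,2S)-2-(1-hydroxyethyl)-1-methyl-4-(propan-2-yl)cyclohex-3-en-1-yl]propan-1-ol (both carbinol epimers at C4)
Conditions: LiAlH4, THF, 0 °C
Reagents that add atoms: none
Why: Hydride reduction of the ester brings C3 to the alcohol level so that both termini can be oxidised together, and the isolated alkene is inert.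

Step 9
Reactants: 11 diol
Product: 12 3-[(1S,2S)-2-acetyl-1-methyl-4-(propan-2-yl)cyclohex-3-en-1-yl]propanal
Conditions: Dess–Martin periodinane (2.5 equiv), NaHCO3, CH2Cl2, 0 °C → rt; used without storage
Reagents that add atoms: none
Why: Double Dess–Martin oxidation converges both C4 epimers to the methyl ketone and gives the C3 aldehyde under non-enolising conditions that preserve C5 and the position of C6=C7.

Step 10
Reactants: 12 keto aldehyde
Product: 13 (5βH)-eudesm-6-ene-3α,4α-diol (cis-fused; CH3-4 β)
Conditions: SmI2 (2.5 equiv, 0.1 M in THF), t-BuOH (2 equiv), THF, −78 °C → rt, high dilution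
Reagents that add atoms: none
Why: In this SmI2 pinacol cyclisation of a 1,6-keto aldehyde the aldehyde ketyl adds to the ketone held on the same trivalent samarium, which makes the two oxygens cis; of the chair-like closures, the one with the C4 methyl equatorial and the forming C3–C4 bond anti to the C5–C6(sp2) bond (rather than gauche to both C6 and C10) should be preferred, placing both hydroxyls on the α face, trans to H5 and CH3-10.

Step 11
Reactants: 13 ene diol
Product: 14 (5βH)-eudesm-6-ene-3α,4α,8-triol (C8 configuration undefined)
Conditions: SeO2 (30 mol%), t-BuOOH (3 equiv, decane), CH2Cl2, rt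
Reagents that add atoms: tert-butyl hydroperoxide, CC(C)(C)OO (terminal oxygen source); selenium dioxide, O=[Se]=O (relays the oxygen)
Why: Catalytic SeO2/t-BuOOH allylic hydroxylation (ene reaction then [2,3]-shift) of a trisubstituted ring alkene goes to the ring CH2 next to the more substituted carbon, here C8 (CH2 reacts before the isopropyl CH, and C5–H sits at the less substituted terminus); the C8 configuration is irrelevant because step 12 removes it.

Step 12
Reactants: 14 triol
Product: 15 3α,4α-dihydroxy-(5βH)-eudesm-6-en-8-one
Conditions: activated MnO2 (excess), CH2Cl2, rt, short contact time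
Reagents that add atoms: none
Why: Activated MnO2 oxidises allylic alcohols far faster than saturated secondary or tertiary ones, so only C8–OH is taken to the ketone.

Step 13
Reactants: 15 enone diol
Product: 16 3α,4α-dihydroxy-(5βH)-eudesman-8-one as a mixture of C7 epimers
Conditions: H2 (1 atm), Pd/C (10 wt%), EtOAc, rt
Reagents that add atoms: none
Why: Heterogeneous hydrogenation saturates the only C=C bond before the reducible angelate is introduced, and the facial outcome at C7 need not be controlled because C7 is α to the ketone.

Step 14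
Reactants: 16 C7-epimeric keto diol
Product: 17 3α,4α-dihydroxy-(5βH,7αH)-eudesman-8-one (isopropyl β)
Conditions: K2CO3 (30 mol%), MeOH, rt
Reagents that add atoms: none
Why: Base-mediated enolisation equilibrates C7 under thermodynamic control: only the chair–chair form with CH3-4 equatorial avoids a syn-diaxial CH3-4/CH3-10 contact, and in that form the β-isopropyl group is equatorial while an α-isopropyl group would be axial and syn to C4.

Step 15
Reactants: 17 keto diol; 18 angelic acid
Product: 20 3α-angeloyloxy-4α-hydroxy-(5βH,7αH)-eudesman-8-one, via mixed anhydride 19 (not isolated)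
Conditions: 18, 2,4,6-trichlorobenzoyl chloride, Et3N, toluene, rt; then 17, 80 °C
Reagents that add atoms: 2,4,6-trichlorobenzoyl chloride, O=C(Cl)c1c(Cl)cc(Cl)cc1Cl (its atoms appear only in intermediate 19)
Why: Yamaguchi-type mixed-anhydride acylation without a nucleophilic catalyst is the established way to transfer the angeloyl group without Z to E isomerisation, and only the equatorial secondary C3–OH reacts because the axial tertiary C4–OH is too hindered.

Step 16
Reactants: 20 hydroxy angelate
Product: 21 target, 4α-acetoxy-3α-angeloyloxy-(5βH,7αH)-eudesman-8-one = (1S,2R,4aR,7R,8aS)-1-acetoxy-1,4a-dimethyl-6-oxo-7-(propan-2-yl)decahydronaphthalen-2-yl (Z)-2-methylbut-2-enoate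
Conditions: Ac2O (excess), 4-dimethylaminopyridine (0.5 equiv), Et3N, CH2Cl2, 40 °C, prolonged
Reagents that add atoms: acetic anhydride, CC(=O)OC(C)=O
Why: DMAP-catalysed acyl transfer with excess anhydride can esterify tertiary alcohols; the angelate on the secondary oxygen has no driving force to migrate, and no stereocentre is touched.

## Compound list

1 | 3-methylbut-1-yne | CC(C)C#C | starting material
2 | allyl tert-butyldimethylsilyl ether | C=CCO[Si](C)(C)C(C)(C)C | starting material
3 | (E)-tert-butyl(dimethyl)[(5-methyl-4-methylidenehex-2-en-1-yl)oxy]silane | C=C(C(C)C)/C=C/CO[Si](C)(C)C(C)(C)C | intermediate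
4 | methacrolein | C=C(C)C=O | starting material
5 | (1R,2S)-2-{[tert-butyl(dimethyl)silyl]oxymethyl}-1-methyl-4-(propan-2-yl)cyclohex-3-ene-1-carbaldehyde | O=C[C@]1(C)CCC(C(C)C)=C[C@@H]1CO[Si](C)(C)C(C)(C)C | intermediate
6 | methyl (E)-3-[(1S,2S)-2-(silyloxymethyl)-1-methyl-4-(propan-2-yl)cyclohex-3-en-1-yl]prop-2-enoate | COC(=O)/C=C/[C@]1(C)CCC(C(C)C)=C[C@@H]1CO[Si](C)(C)C(C)(C)C | intermediate
7 | methyl 3-[(1S,2S)-2-(silyloxymethyl)-1-methyl-4-(propan-2-yl)cyclohex-3-en-1-yl]propanoate | COC(=O)CC[C@]1(C)CCC(C(C)C)=C[C@@H]1CO[Si](C)(C)C(C)(C)C | intermediate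
8 | methyl 3-[(1S,2S)-2-(hydroxymethyl)-1-methyl-4-(propan-2-yl)cyclohex-3-en-1-yl]propanoate | COC(=O)CC[C@]1(C)CCC(C(C)C)=C[C@@H]1CO | intermediate
9 | methyl 3-[(1S,2S)-2-formyl-1-methyl-4-(propan-2-yl)cyclohex-3-en-1-yl]propanoate | COC(=O)CC[C@]1(C)CCC(C(C)C)=C[C@@H]1C=O | intermediate
10 | methyl 3-[(1S,2S)-2-(1-hydroxyethyl)-1-methyl-4-(propan-2-yl)cyclohex-3-en-1-yl]propanoate (carbinol epimers) | COC(=O)CC[C@]1(C)CCC(C(C)C)=C[C@@H]1C(C)O | intermediate
11 | 3-[(1S,2S)-2-(1-hydroxyethyl)-1-methyl-4-(propan-2-yl)cyclohex-3-en-1-yl]propan-1-ol (carbinol epimers) | OCCC[C@]1(C)CCC(C(C)C)=C[C@@H]1C(C)O | intermediate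
12 | 3-[(1S,2S)-2-acetyl-1-methyl-4-(propan-2-yl)cyclohex-3-en-1-yl]propanal | O=CCC[C@]1(C)CCC(C(C)C)=C[C@@H]1C(C)=O | intermediate
13 | (5βH)-eudesm-6-ene-3α,4α-diol | O[C@@H]1CC[C@]2(C)CCC(C(C)C)=C[C@@H]2[C@]1(C)O | intermediate
14 | (5βH)-eudesm-6-ene-3α,4α,8-triol (C8 undefined) | O[C@@H]1CC[C@]2(C)CC(O)C(C(C)C)=C[C@@H]2[C@]1(C)O | intermediate
15 | 3α,4α-dihydroxy-(5βH)-eudesm-6-en-8-one | O[C@@H]1CC[C@]2(C)CC(=O)C(C(C)C)=C[C@@H]2[C@]1(C)O | intermediate
16 | 3α,4α-dihydroxy-(5βH)-eudesman-8-one (C7 epimers) | O[C@@H]1CC[C@]2(C)CC(=O)C(C(C)C)C[C@@H]2[C@]1(C)O | intermediate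
17 | 3α,4α-dihydroxy-(5βH,7αH)-eudesman-8-one | O[C@@H]1CC[C@]2(C)CC(=O)[C@@H](C(C)C)C[C@@H]2[C@]1(C)O | intermediate
18 | angelic acid, (Z)-2-methylbut-2-enoic acid | C/C=C(/C)C(=O)O | starting material
19 | angelic 2,4,6-trichlorobenzoic anhydride | C/C=C(/C)C(=O)OC(=O)c1c(Cl)cc(Cl)cc1Cl | intermediate
20 | 3α-angeloyloxy-4α-hydroxy-(5βH,7αH)-eudesman-8-one | C/C=C(/C)C(=O)O[C@@H]1CC[C@]2(C)CC(=O)[C@@H](C(C)C)C[C@@H]2[C@]1(C)O | intermediate
21 | 4α-acetoxy-3α-angeloyloxy-(5βH,7αH)-eudesman-8-one | C/C=C(/C)C(=O)O[C@@H]1CC[C@]2(C)CC(=O)[C@@H](C(C)C)C[C@@H]2[C@]1(C)OC(C)=O | target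

## Step count and risks

Total step count: 16. Longest linear sequence: 16 steps, from 1 or 2 to 21.

**Step 2.** Enantiofacial control may erode, either through background cycloaddition promoted by adventitious acid or through the ether oxygen competing for boron. The endo preference may also be incomplete.

The fallback uses resolution in place of asymmetric catalysis:
- Setting out from 3 and 4, the cycloaddition would be run with an achiral Lewis acid (BF3·OEt2, CH2Cl2, −78 °C). This gives the racemic endo adduct, that is 5 together with the mirror-image aldehyde F1.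
- Condensation with (1R,2R)-N,N'-dimethyl-1,2-diphenylethane-1,2-diamine (molecular sieves, Et2O) would convert the pair into two diastereomers, the imidazolidine of 5 F2 and the imidazolidine of the mirror-image aldehyde F3.
- These should be separable by chromatography, which would also remove any exo adduct.
- Mild biphasic acid hydrolysis of F2 comes back to the route at 5.

**Step 10.** Facial selectivity of the ring closure may be poor. The two chair-like closures that keep the C4 methyl equatorial differ only modestly in energy, so closure onto the β face may compete, as may simple carbonyl reduction.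

The fallback uses alkene formation followed by stereospecific anti-addition and inversion in place of reductive diol formation:
- Setting out from 12, McMurry coupling with low-valent titanium (TiCl3(DME)1.5, Zn–Cu, DME, reflux, slow addition) would give (5βH)-eudesma-3,6-diene F4.
- Woodward–Prévost cis-hydroxylation (I2, AgOAc, AcOH; then H2O, heat) starts with reversible iodonium formation and a Markovnikov, trans-diaxial opening.
- Only the ring A alkene offers a path for this opening that is free of a syn-axial iodine–carbon contact (iodine at C3β, acetate at C4α). The product would be 4α-acetoxy-3β-iodo-(5βH)-eudesm-6-ene F5.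
- Silver-assisted displacement of iodide from the α face by the neighbouring acetate, followed by hydrolysis, would give 4α-acetoxy-(5βH)-eudesm-6-en-3α-ol F6.
- K2CO3/MeOH comes back to the route at 13.

**Step 11.** Allylic oxidation may be sluggish or misdirected. The ene attack takes place on a hindered trisubstituted alkene flanked by the axial C10 methyl, selenium may be tied up by the cis-diol, and the isopropyl methine may be attacked.

The fallback uses hydrogen-atom abstraction on a protected diol in place of the ene/[2,3] pathway on the free diol: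
- Setting out from 13, 2,2-dimethoxypropane with pyridinium p-toluenesulfonate would give the 3α,4α-O-isopropylidene ene F7.
- CrO3/3,5-dimethylpyrazole (CH2Cl2, −20 °C) can carry only the C8 methylene through to a carbonyl group. It would give the 3α,4α-O-isopropylidene enone F8 directly.
- Aqueous acetic acid comes back to the route at 15.

Further compounds
F1 | step 2 | (1S,2R)-2-{[tert-butyl(dimethyl)silyl]oxymethyl}-1-methyl-4-(propan-2-yl)cyclohex-3-ene-1-carbaldehyde (mirror image of 5) | O=C[C@@]1(C)CCC(C(C)C)=C[C@H]1CO[Si](C)(C)C(C)(C)C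
F2 | step 2 | (4R,5R)-1,3-dimethyl-4,5-diphenylimidazolidin-2-yl derivative of 5 | CN1[C@H](c2ccccc2)[C@@H](c2ccccc2)N(C)C1[C@]3(C)CCC(C(C)C)=C[C@@H]3CO[Si](C)(C)C(C)(C)C
F3 | step 2 | (4R,5R)-1,3-dimethyl-4,5-diphenylimidazolidin-2-yl derivative of F1 | CN1[C@H](c2ccccc2)[C@@H](c2ccccc2)N(C)C1[C@@]3(C)CCC(C(C)C)=C[C@H]3CO[Si](C)(C)C(C)(C)C
F4 | step 10 | (5βH)-eudesma-3,6-diene | CC1=CCC[C@]2(C)CCC(C(C)C)=C[C@@H]21
F5 | step 10 | 4α-acetoxy-3β-iodo-(5βH)-eudesm-6-ene | I[C@H]1CC[C@]2(C)CCC(C(C)C)=C[C@@H]2[C@]1(C)OC(C)=O
F6 | step 10 | 4α-acetoxy-(5βH)-eudesm-6-en-3α-ol | O[C@@H]1CC[C@]2(C)CCC(C(C)C)=C[C@@H]2[C@]1(C)OC(C)=O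
F7 | step 11 | 3α,4α-O-isopropylidene-(5βH)-eudesm-6-ene-3,4-diol | CC1(C)O[C@@H]2CC[C@]3(C)CCC(C(C)C)=C[C@@H]3[C@]2(C)O1
F8 | step 11 | 3α,4α-O-isopropylidenedioxy-(5βH)-eudesm-6-en-8-one | CC1(C)O[C@@H]2CC[C@]3(C)CC(=O)C(C(C)C)=C[C@@H]3[C@]2(C)O1
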